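## The problem

Compound 19 is an achiral diaryl ether. Ring A is a methyl benzoate: the ester sits on C1 between a prenyl ether (C2) and the bridging oxygen (C6), with a methyl group at C4. Ring B carries the bridging oxygen at C1' between a hydroxymethyl group (C2') and a methoxy group (C6'), with a second methoxy group at C4'.

The hard bond is C6–O–C1'. C1' is flanked on both sides, C6 lies next to the ester, and both rings are electron-rich, so neither SNAr nor a copper- or palladium-mediated coupling of a 2,6-disubstituted phenol with a ring A halide is attractive. The target has no stereocentre, so there is nothing to relay; the one stereocentre the route creates is a racemic spiro carbon that is destroyed again.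

The fragile groups are:
- the aryl prenyl ether (strong or Lewis acid, Claisen rearrangement on strong heating, hydrogenation, DDQ, SeO2, zerovalent palladium);
- the benzylic alcohol;
- the ester, which is hindered towards late esterification yet can be attacked by the neighbouring benzylic alkoxide to give an eight-membered lactone.

Four different O-alkyl groups must also be placed without regiochemical ambiguity.

The enabling feature is that C1' is bonded only to oxygen, C2' and C6'. It can therefore start as an O–CH2 group that is alkylated twice. The ester carbon on C1 sits ortho to that oxygen, so O–CH2–C(=O) closed onto ring A is a benzofuran-3(2H)-one whose C2 is doubly nucleophilic. The oxygen pattern of ring B (C4', C6') with carbon at C2' maps onto a 1-alkoxy-1,4-diyn-3-one.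

## Retrosynthesis

**19 to 17.** The last operations are functional-group changes: the O–Si bond of silyl ether 18 and the C4' O–CH3 bond, which leads back to phenol 17. The hydroxymethyl group must be masked because a free alcohol would add to an ynone, and the C4' oxygen cannot be carried as a methyl ether because it is the carbonyl of the ring B precursor. Both forward steps are routine; the only demand is that desilylation does not generate an alkoxide next to the ester.

**17 to 16.** The ester C–OMe bond is cut and C1' is reconnected to the ester carbon, giving spiro dienone 16. The alternative cuts at C6–O or C1'–O would require coupling a doubly flanked phenol to an unactivated ring. In 16 the aryl–oxygen bond is simply part of a furanone, and ring B is a cyclohexa-2,5-dienone one fragmentation away from a phenoxide. The forward reaction asks methoxide to attack the furanone ketone, not to be lost on the dienone.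

**16 to 8 and 14.** Both bonds from C1' into ring B (C1'–C2' and C1'–C6') are cut, giving benzofuranone 8 and diynone 14. An enynone partner would need a later dehydrogenation with oxidants that endanger the prenyl group. A biomimetic phenol coupling of a benzophenone would need a longer precursor and an oxidant. The diynone delivers the dienone oxidation level directly. The two precursors have no ring B and no stereochemistry. The forward reaction needs C-alkylation of the enolate twice, the second time intramolecularly.

**14 to 9 and 11.** Oxidation-level adjustment leads to carbinol 13. Cutting the C2–C3 bond of 13 gives ynal 10 and lithium methoxyacetylide 12, which is made in the flask from chloroacetaldehyde dimethyl acetal 11. Ynal 10 comes from silyl propargyl ether 9 by formylation. The aldehyde route is preferred to an acyl substitution because the amine from the acetylide generation cannot harm a carbinol, whereas it would add to a free ynone.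

**8 to 1, 2 and 4.** Loss of a carboxyl group via acid 7 leads to β-keto ester 6. Its C2–C3 bond is a Dieckmann bond, leading to diester 5. Two ether disconnections lead to salicylate 3 and methyl bromoacetate 4, then to methyl 2,6-dihydroxy-4-methylbenzoate 1 and prenyl bromide 2. Direct acylation of orcinol would go to the wrong ring position; starting from 1 fixes the 1,2,3-pattern. The forward sequence needs only monoalkylation of a symmetrical diol.

## Roads not taken

**Alternative 1: aryne, phenoxide and carbon dioxide.**
- Cut: the O–C6 and C1–carboxyl bonds of ring A.
- Forward key step: CsF releases an aryne from silyl triflate A2; phenoxide A3 adds at C6 and the C1 aryl anion is trapped by carbon dioxide, giving acid A1.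
- Merits: this is the most convergent plan, both rings are used intact, and the known preference of 3-alkoxyarynes places the anion exactly at C1.
- Weak points: A3 is a 2,6-disubstituted phenoxide competing with fluoride. The aryl anion is protonated by any phenol or adventitious water faster than it is carboxylated, giving the ether without the carboxyl group. Carbon dioxide also ties up the phenoxide as a carbonate. The three-component trapping is established mainly for amines. A2 and A3 each need several steps, and A1 still needs esterification of a doubly flanked acid, removal of two acetals and a selective prenylation.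
- Comparison: alternative 1 is better in convergence and avoids a sensitive ynol ether ketone. The chosen plan sets against this an aryl–oxygen bond made by a trivial alkylation and a key step of a reaction type with direct precedent on benzofuranones.

**Alternative 2: Michael–Claisen benzannulation.**
- Cut: C4–C5 and C1–C2 of ring A.
- Forward key step: the dienolate of aryloxycrotonate A5 (LiN(iPr)2) adds through its γ-carbon to methyl but-2-ynoate A6, then closes by Claisen condensation to salicylate A4.
- Merits: ring B arrives complete from phenol A7, so no late methylation is needed, and the prenyl group is put on last and never exposed; the end game is one step shorter than in the chosen plan.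
- Weak points: lithium dienolates of crotonates prefer α-attack. The β-aryloxy group is a leaving group, so the dienolate can shed aryloxide to an allenoate. A6 has acidic propargylic hydrogens that quench the dienolate. A7 must be built first and added in a hindered oxa-Michael reaction.
- Comparison: the end game of alternative 2 is better. The chosen plan sets against it a carbon acid that can react only at one carbon, a non-enolisable acceptor, and commercial ring A material.

**Alternative 3: polyketide-type aldol folding.**
- Cut: C1'–C2' of ring B.
- Forward key step: mild base makes the aryloxy CH2 of triketone A9 attack the acetal-bearing ketone; dehydration and enolisation give resorcinol A8.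
- Merits: like the chosen plan, ring B grows on the O–CH2 carbon, from cheap acyclic carbon, with no ynol ether; both phenols of A8 are methylated in one operation.
- Weak points: the C1' methylene is the least acidic of three and sits ortho to the ring A ester, so its carbanion is set up for Dieckmann closure to a benzofuranone. The triketone can also close through oxygen to a pyranone or by other aldol modes. Building A9 needs polyanion acylation in the presence of the benzoate. The end game needs acidic acetal hydrolysis beside the prenyl ether, then a reduction.
- Comparison: alternative 3 is as good in step count after the key step and better in reagent cost. The chosen plan sets against it that the competing Dieckmann closure is used on purpose and then reversed, so chemoselectivity is not left to chance.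

Key step: step 8

Assumption: methyl 2,6-dihydroxy-4-methylbenzoate 1 and tert-butyldimethyl(prop-2-yn-1-yloxy)silane 9 are taken as purchasable; each is one routine operation from 2,6-dihydroxy-4-methylbenzoic acid or propargyl alcohol if it has to be made.

## Route

Step 1
Reactants: 1 methyl 2,6-dihydroxy-4-methylbenzoate; 2 prenyl bromide (1-bromo-3-methylbut-2-ene)
Product: 3 methyl 2-hydroxy-4-methyl-6-(3-methylbut-2-enyloxy)benzoate
Conditions: 2 (1.05 equiv), K2CO3 (1.1 equiv), acetone, reflux
Reagents that add atoms: none
Why: Williamson ether synthesis; after the first alkylation the remaining hydroxyl is held in a hydrogen bond to the ester carbonyl and is the weaker nucleophile, so one equivalent of halide should stop at the monoether.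

Step 2
Reactants: 3 methyl 2-hydroxy-4-methyl-6-(3-methylbut-2-enyloxy)benzoate; 4 methyl bromoacetate
Product: 5 methyl 2-(2-methoxy-2-oxoethoxy)-4-methyl-6-(3-methylbut-2-enyloxy)benzoate
Conditions: 4 (1.3 equiv), K2CO3, DMF, 60 °C
Reagents that add atoms: none
Why: Williamson ether synthesis on the hydrogen-bonded salicylate hydroxyl, which needs the dipolar solvent and gentle heating; the reactive α-halo ester compensates for the low nucleophilicity.

Step 3
Reactants: 5 methyl 2-(2-methoxy-2-oxoethoxy)-4-methyl-6-(3-methylbut-2-enyloxy)benzoate
Product: 6 methyl 3-hydroxy-6-methyl-4-(3-methylbut-2-enyloxy)-1-benzofuran-2-carboxylate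
Conditions: KOtBu (1.2 equiv), THF, 0 °C → rt; cold 1 M HCl work-up
Reagents that add atoms: none
Why: Dieckmann condensation; the carbanion of the aryloxyacetate attacks the neighbouring benzoate carbonyl (5-exo-trig), methoxide is lost, and deprotonation of the product to an aromatic benzofuran-3-olate drives the equilibrium.

Step 4
Reactants: 6 methyl 3-hydroxy-6-methyl-4-(3-methylbut-2-enyloxy)-1-benzofuran-2-carboxylate
Product: 8 6-methyl-4-(3-methylbut-2-enyloxy)benzofuran-3(2H)-one, via 3-hydroxybenzofuran-2-carboxylic acid 7 (not isolated)
Conditions: NaOH, MeOH–H2O, reflux, argon; then 1 M HCl to pH 2, 40 °C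
Reagents that add atoms: none
Why: Ester saponification, then decarboxylation of the β-keto acid tautomer of 7 on acidification; the free benzofuranone forms only in the acidic stage, so it is not exposed to base and air (oxidative dimerisation), and the short contact with dilute acid should spare the aryl prenyl ether.

Step 5
Reactants: 9 tert-butyldimethyl(prop-2-yn-1-yloxy)silane
Product: 10 4-(tert-butyldimethylsilyloxy)but-2-ynal
Conditions: n-BuLi, THF, −78 °C; DMF, −78 → 0 °C; poured into cold aq. KH2PO4
Reagents that add atoms: N,N-dimethylformamide, CN(C)C=O
Why: Formylation of a lithium acetylide with DMF; the hemiaminal alkoxide survives until the inverse quench into phosphate buffer, which keeps dimethylamine protonated so that it cannot add to the ynal.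

Step 6
Reactants: 10 4-(tert-butyldimethylsilyloxy)but-2-ynal; 11 chloroacetaldehyde dimethyl acetal (2-chloro-1,1-dimethoxyethane)
Product: 13 6-(tert-butyldimethylsilyloxy)-1-methoxyhexa-1,4-diyn-3-ol (racemic), via lithium methoxyacetylide 12 (not isolated)
Conditions: 11, LiNEt2 (3 equiv, from Et2NH and n-BuLi), THF, 0 °C; then 10, −78 °C; aq. NH4Cl
Reagents that add atoms: none
Why: Threefold action of the lithium amide on 11 (loss of methanol, loss of HCl, deprotonation) is the standard in situ entry to a lithium alkoxyacetylide, which adds 1,2 to the aldehyde at low temperature; the carbinol centre forms racemic and is removed in step 7.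

Step 7
Reactants: 13 6-(tert-butyldimethylsilyloxy)-1-methoxyhexa-1,4-diyn-3-ol
Product: 14 6-(tert-butyldimethylsilyloxy)-1-methoxyhexa-1,4-diyn-3-one
Conditions: MnO2 (activated, excess), CH2Cl2, 0 °C → rt; filtered and used at once
Reagents that add atoms: none
Why: MnO2 oxidation of a doubly propargylic alcohol under neutral heterogeneous conditions, the usual access to alkoxyethynyl ketones; filtration alone isolates the acid- and nucleophile-sensitive product.

Step 8
Reactants: 8 6-methyl-4-(3-methylbut-2-enyloxy)benzofuran-3(2H)-one; 14 6-(tert-butyldimethylsilyloxy)-1-methoxyhexa-1,4-diyn-3-one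
Product: 16 racemic 2'-(tert-butyldimethylsilyloxymethyl)-6'-methoxy-6-methyl-4-(3-methylbut-2-enyloxy)-3H-spiro[1-benzofuran-2,1'-cyclohexa-2',5'-diene]-3,4'-dione, via Z-configured mono-Michael adduct 15 (not isolated)
Conditions: KOtBu (0.1 equiv), THF, −20 °C → rt, argon; 8 and base added slowly to 14 (1.1 equiv)
Reagents that add atoms: none
Why: Base-catalysed double Michael ([5+1]) spiroannulation, the reaction type known for benzofuran-3(2H)-ones with alkoxyethynyl vinyl ketones, applied here to a cross-conjugated diynone so that ring B arrives at the dienone oxidation level. The potassium enolate of 8 adds through C2 to C5 of 14, the alkyne terminus that bears the silyloxymethyl group and is not deactivated by oxygen donation; proton transfer from a further molecule of 8 gives 15 and carries the chain. The remaining C2–H of 15 lies between the ketone and the new enone and is removed again, and the E and Z isomers of 15 interconvert through this extended enolate, so the Z isomer can close. Ring B closes by 6-endo-dig conjugate addition of C2 to the methoxy-bearing C1, forming C1'–C6' after C1'–C2'; the reverse order of additions leads to the same product. The spiro carbon is the only new stereocentre; nothing controls it, 16 is racemic, and the centre disappears in step 9. The step needs C- rather than O-attack of the ambident enolate, which the soft acceptor favours. It also needs ring closure rather than attack of a second enolate, which the intramolecular second addition and the slow addition of 8 secure. The base is kept catalytic so that tert-butoxide neither adds to the ynol ether nor opens the product.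

Step 9
Reactants: 16 racemic spiro dienone from step 8
Product: 17 methyl 2-[2-(tert-butyldimethylsilyloxymethyl)-4-hydroxy-6-methoxyphenoxy]-4-methyl-6-(3-methylbut-2-enyloxy)benzoate
Conditions: NaOMe (1.5 equiv), MeOH–THF, 0 °C → rt; AcOH quench
Reagents that add atoms: sodium methoxide, [Na+].[O-]C
Why: Retro-Claisen (retro-Dieckmann) fragmentation driven by aromatisation, known for grisa-2',5'-diene-3,4'-diones, which open to diaryl ether esters; methoxide adds to the furanone ketone and the tetrahedral intermediate expels C1', whose electron pair flows into the dienone to give the C4' phenoxide. Conjugate addition of methoxide to the dienone is reversible (degenerate at C6') and drains into the irreversible opening; the primary silyl ether and the prenyl ether are stable to methoxide at this temperature.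

Step 10
Reactants: 17 methyl 2-[2-(tert-butyldimethylsilyloxymethyl)-4-hydroxy-6-methoxyphenoxy]-4-methyl-6-(3-methylbut-2-enyloxy)benzoate
Product: 18 methyl 2-[2-(tert-butyldimethylsilyloxymethyl)-4,6-dimethoxyphenoxy]-4-methyl-6-(3-methylbut-2-enyloxy)benzoate
Conditions: MeI, K2CO3, acetone, 40 °C
Reagents that add atoms: iodomethane, CI
Why: Williamson methylation of the only phenol, which is unhindered (hydrogen on both neighbours); nothing else in the molecule is alkylated under carbonate.

Step 11
Reactants: 18 methyl 2-[2-(tert-butyldimethylsilyloxymethyl)-4,6-dimethoxyphenoxy]-4-methyl-6-(3-methylbut-2-enyloxy)benzoate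
Product: 19 methyl 2-[2-(hydroxymethyl)-4,6-dimethoxyphenoxy]-4-methyl-6-(3-methylbut-2-enyloxy)benzoate
Conditions: Bu4NF, AcOH (1:1), THF, 0 °C → rt
Reagents that add atoms: none
Why: Fluoride cleavage of a primary silyl ether; acetic acid buffers the medium so that no benzylic alkoxide builds up that could attack the neighbouring ester and close an eight-membered lactone, and ester and prenyl ether are inert.

## Compound list

1 | methyl 2,6-dihydroxy-4-methylbenzoate | COC(=O)c1c(O)cc(C)cc1O | starting material
2 | prenyl bromide (1-bromo-3-methylbut-2-ene) | CC(C)=CCBr | starting material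
3 | methyl 2-hydroxy-4-methyl-6-(3-methylbut-2-enyloxy)benzoate | COC(=O)c1c(O)cc(C)cc1OCC=C(C)C | intermediate
4 | methyl bromoacetate | COC(=O)CBr | starting material
5 | methyl 2-(2-methoxy-2-oxoethoxy)-4-methyl-6-(3-methylbut-2-enyloxy)benzoate | COC(=O)COc1cc(C)cc(OCC=C(C)C)c1C(=O)OC | intermediate
6 | methyl 3-hydroxy-6-methyl-4-(3-methylbut-2-enyloxy)-1-benzofuran-2-carboxylate | COC(=O)c1oc2cc(C)cc(OCC=C(C)C)c2c1O | intermediate
7 | 3-hydroxy-6-methyl-4-(3-methylbut-2-enyloxy)-1-benzofuran-2-carboxylic acid | OC(=O)c1oc2cc(C)cc(OCC=C(C)C)c2c1O | intermediate (not isolated)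
8 | 6-methyl-4-(3-methylbut-2-enyloxy)benzofuran-3(2H)-one | CC(C)=CCOc1cc(C)cc2OCC(=O)c12 | intermediate
9 | tert-butyldimethyl(prop-2-yn-1-yloxy)silane | C#CCO[Si](C)(C)C(C)(C)C | starting material
10 | 4-(tert-butyldimethylsilyloxy)but-2-ynal | O=CC#CCO[Si](C)(C)C(C)(C)C | intermediate
11 | chloroacetaldehyde dimethyl acetal (2-chloro-1,1-dimethoxyethane) | COC(CCl)OC | starting material
12 | lithium methoxyacetylide | [Li]C#COC | intermediate (not isolated)
13 | 6-(tert-butyldimethylsilyloxy)-1-methoxyhexa-1,4-diyn-3-ol (racemic) | COC#CC(O)C#CCO[Si](C)(C)C(C)(C)C | intermediate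
14 | 6-(tert-butyldimethylsilyloxy)-1-methoxyhexa-1,4-diyn-3-one | COC#CC(=O)C#CCO[Si](C)(C)C(C)(C)C | intermediate
15 | 2-[(Z)-1-(tert-butyldimethylsilyloxy)-6-methoxy-4-oxohex-2-en-5-yn-2-yl]-6-methyl-4-(3-methylbut-2-enyloxy)benzofuran-3(2H)-one (racemic) | CC(C)=CCOc1cc(C)cc2OC(C(=O)c12)/C(CO[Si](C)(C)C(C)(C)C)=C\C(=O)C#COC | intermediate (not isolated)
16 | 2'-(tert-butyldimethylsilyloxymethyl)-6'-methoxy-6-methyl-4-(3-methylbut-2-enyloxy)-3H-spiro[1-benzofuran-2,1'-cyclohexa-2',5'-diene]-3,4'-dione (racemic at the spiro carbon) | CC(C)=CCOc1cc(C)cc2OC3(C(=O)c12)C(CO[Si](C)(C)C(C)(C)C)=CC(=O)C=C3OC | intermediate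
17 | methyl 2-[2-(tert-butyldimethylsilyloxymethyl)-4-hydroxy-6-methoxyphenoxy]-4-methyl-6-(3-methylbut-2-enyloxy)benzoate | COC(=O)c1c(OCC=C(C)C)cc(C)cc1Oc1c(CO[Si](C)(C)C(C)(C)C)cc(O)cc1OC | intermediate
18 | methyl 2-[2-(tert-butyldimethylsilyloxymethyl)-4,6-dimethoxyphenoxy]-4-methyl-6-(3-methylbut-2-enyloxy)benzoate | COC(=O)c1c(OCC=C(C)C)cc(C)cc1Oc1c(CO[Si](C)(C)C(C)(C)C)cc(OC)cc1OC | intermediate
19 | methyl 2-[2-(hydroxymethyl)-4,6-dimethoxyphenoxy]-4-methyl-6-(3-methylbut-2-enyloxy)benzoate | COC(=O)c1c(OCC=C(C)C)cc(C)cc1Oc1c(CO)cc(OC)cc1OC | target

## Step count and least certain steps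

Total: 11 steps. Longest linear sequence: 8 steps (steps 1–4 and 8–11 from 1); the diynone arm is 3 steps (5–7).

**Step 8 (key step).** The most likely failures are capture of the mono-adduct by a second enolate, oligomerisation of the diynone, or O-alkylation, all of which compete with the 6-endo-dig closure; the enolate could also add to the product dienone. The fallback is the enynone version of the annulation followed by dehydrogenation; it sets out from 8 and returns at 16.
- (Z)-But-2-ene-1,4-diol is monosilylated to (Z)-4-(tert-butyldimethylsilyloxy)but-2-en-1-ol F1.
- Oxidation with pyridinium chlorochromate, with isomerisation, gives (E)-4-(tert-butyldimethylsilyloxy)but-2-enal F2.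
- Addition of 12 (generated as in step 6) gives (E)-6-(tert-butyldimethylsilyloxy)-1-methoxyhex-4-en-1-yn-3-ol F3, and MnO2 gives (E)-6-(tert-butyldimethylsilyloxy)-1-methoxyhex-4-en-1-yn-3-one F4.
- KOtBu-catalysed double Michael addition of 8 to F4 gives 6'-(tert-butyldimethylsilyloxymethyl)-2'-methoxy-6-methyl-4-(3-methylbut-2-enyloxy)-3H-spiro[1-benzofuran-2,1'-cyclohex-2'-ene]-3,4'-dione F5 as a mixture of diastereomers, all of which converge.
- LiN(SiMe3)2 and Me3SiCl convert F5 at C5' into the trimethylsilyl dienol ether F6, and Saegusa–Ito oxidation with Pd(OAc)2 in MeCN introduces the C5'–C6' double bond to give 16. This avoids SeO2 and DDQ, which would attack the prenyl group.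

**Step 6.** The likely failures are incomplete elimination from 11, leaving the acetylide in deficit, and conjugate addition of lithium amide or diethylamine to ynal 10. The fallback generates 12 without any amine; it sets out from 10 and returns at 13. Trichloroethylene and NaOMe give (E)-1,2-dichloro-1-methoxyethene F7. Two equivalents of n-BuLi at −78 °C convert it into 12 by deprotonation, loss of LiCl and chlorine–lithium exchange, and 10 is then added.

**Step 7.** The likely failure is loss of the diynone on the oxidant surface or during isolation, through hydration of the ynol ether or oligomerisation. The fallback reaches the ketone by acyl substitution without an oxidation; it sets out from 9 and returns at 14. Lithiated 9 is acylated with N-methoxy-N-methylcarbamoyl chloride to give 4-(tert-butyldimethylsilyloxy)-N-methoxy-N-methylbut-2-ynamide F8. Addition of 12 at −78 °C (Weinreb ketone synthesis) gives a chelated adduct that releases 14 only on inverse quench into cold phosphate buffer, where the amines are protonated.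

**Step 9.** The likely failures are slow attack of solvated methoxide at the flanked, electron-rich furanone carbonyl and methanolysis of the silyl ether on prolonged exposure. The fallback opens the ring with hydroxide and installs both methyl groups afterwards; it sets out from 16 and returns at 18, skipping 17. LiOH in THF–H2O gives 2-[2-(tert-butyldimethylsilyloxymethyl)-4-hydroxy-6-methoxyphenoxy]-4-methyl-6-(3-methylbut-2-enyloxy)benzoic acid F9. Excess MeI with K2CO3 in DMF then methylates carboxylate and phenoxide together.

## Further compounds

F1 | step 8 | (Z)-4-(tert-butyldimethylsilyloxy)but-2-en-1-ol | CC(C)(C)[Si](C)(C)OC/C=C\CO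
F2 | step 8 | (E)-4-(tert-butyldimethylsilyloxy)but-2-enal | CC(C)(C)[Si](C)(C)OC/C=C/C=O
F3 | step 8 | (E)-6-(tert-butyldimethylsilyloxy)-1-methoxyhex-4-en-1-yn-3-ol (racemic) | COC#CC(O)/C=C/CO[Si](C)(C)C(C)(C)C
F4 | step 8 | (E)-6-(tert-butyldimethylsilyloxy)-1-methoxyhex-4-en-1-yn-3-one | COC#CC(=O)/C=C/CO[Si](C)(C)C(C)(C)C
F5 | step 8 | 6'-(tert-butyldimethylsilyloxymethyl)-2'-methoxy-6-methyl-4-(3-methylbut-2-enyloxy)-3H-spiro[1-benzofuran-2,1'-cyclohex-2'-ene]-3,4'-dione (mixture of racemic diastereomers) | CC(C)=CCOc1cc(C)cc2OC3(C(=O)c12)C(CO[Si](C)(C)C(C)(C)C)CC(=O)C=C3OC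
F6 | step 8 | trimethylsilyl dienol ether of F5 (4'-trimethylsilyloxy-2',4'-diene, racemic diastereomers) | CC(C)=CCOc1cc(C)cc2OC3(C(=O)c12)C(CO[Si](C)(C)C(C)(C)C)C=C(O[Si](C)(C)C)C=C3OC
F7 | step 6 | (E)-1,2-dichloro-1-methoxyethene | CO/C(Cl)=C\Cl
F8 | step 7 | 4-(tert-butyldimethylsilyloxy)-N-methoxy-N-methylbut-2-ynamide | CON(C)C(=O)C#CCO[Si](C)(C)C(C)(C)C
F9 | step 9 | 2-[2-(tert-butyldimethylsilyloxymethyl)-4-hydroxy-6-methoxyphenoxy]-4-methyl-6-(3-methylbut-2-enyloxy)benzoic acid | OC(=O)c1c(OCC=C(C)C)cc(C)cc1Oc1c(CO[Si](C)(C)C(C)(C)C)cc(O)cc1OC
A1 | alternative 1 | 2-[2,4-dimethoxy-6-(methoxymethoxymethyl)phenoxy]-6-(methoxymethoxy)-4-methylbenzoic acid | COCOc1cc(C)cc(Oc2c(COCOC)cc(OC)cc2OC)c1C(=O)O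
A2 | alternative 1 | 3-(methoxymethoxy)-5-methyl-2-(trimethylsilyl)phenyl trifluoromethanesulfonate | COCOc1cc(C)cc(OS(=O)(=O)C(F)(F)F)c1[Si](C)(C)C
A3 | alternative 1 | 2,4-dimethoxy-6-(methoxymethoxymethyl)phenol | COCOCc1cc(OC)cc(OC)c1O
A4 | alternative 2 | methyl 2-[2-(tert-butyldimethylsilyloxymethyl)-4,6-dimethoxyphenoxy]-6-hydroxy-4-methylbenzoate | COC(=O)c1c(O)cc(C)cc1Oc1c(CO[Si](C)(C)C(C)(C)C)cc(OC)cc1OC
A5 | alternative 2 | methyl (E)-3-[2-(tert-butyldimethylsilyloxymethyl)-4,6-dimethoxyphenoxy]but-2-enoate | COC(=O)/C=C(\C)Oc1c(CO[Si](C)(C)C(C)(C)C)cc(OC)cc1OC
A6 | alternative 2 | methyl but-2-ynoate | CC#CC(=O)OC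
A7 | alternative 2 | 2-(tert-butyldimethylsilyloxymethyl)-4,6-dimethoxyphenol | COc1cc(CO[Si](C)(C)C(C)(C)C)c(O)c(OC)c1
A8 | alternative 3 | methyl 2-[2-(dimethoxymethyl)-4,6-dihydroxyphenoxy]-4-methyl-6-(3-methylbut-2-enyloxy)benzoate | COC(=O)c1c(OCC=C(C)C)cc(C)cc1Oc1c(C(OC)OC)cc(O)cc1O
A9 | alternative 3 | methyl 2-(7,7-dimethoxy-2,4,6-trioxoheptyloxy)-4-methyl-6-(3-methylbut-2-enyloxy)benzoate | COC(=O)c1c(OCC=C(C)C)cc(C)cc1OCC(=O)CC(=O)CC(=O)C(OC)OC
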